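**Retrosynthetic overview**

1. Feature: the C1 carboxyl of ring A and the C6' hydroxymethyl of ring B sit on the two carbons that flank the diaryl ether oxygen (C6–O–C1'), so the target is the ring-opened (seco) acid of an eight-membered dibenzo[b,g][1,5]dioxocin-5-one lactone.
2. Key disconnection: the C6–O aryl ether bond, formed by copper-mediated intramolecular Ullmann etherification of the benzyl ester that joins the two rings (ring B phenol oxygen onto C6 of ring A). This closes the eight-membered lactone, the only ring built (rings A and B are purchased arenes); hydroxide reopens it before the final MOM removal.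
3. A phenoxide ortho to an acyloxymethyl group can expel the carboxylate as an ortho-quinone methide. The precursor therefore carries iodide at C6, and the phenoxide is generated only as its copper salt, without alkali base, so that closure can run near room temperature.
4. The ester comes from a Mitsunobu union of the ring A acid (6-iodo, MOM on O2, prenyl on C3) with the ring B salicyl alcohol (free O1', MOM on O2').
5. Ring A acid: 2-bromo-6-hydroxybenzoic acid, O-allyl ether, Claisen shift to C3, MOM, cross-metathesis to prenyl, Br/I exchange, saponification. Ring B alcohol: creosol, ortho-formylation, O-demethylation, selective MOM on O2', reduction.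

Key step: step 12

Remark: the target has no stereocentre and no E/Z-isomeric alkene, so no stereocontrol is needed; the four starting materials are taken as purchasable.

**Route**

Step 1
Reactants: 1 2-bromo-6-hydroxybenzoic acid; 2 allyl bromide
Product: 4 methyl 2-(allyloxy)-6-bromobenzoate, via methyl 2-bromo-6-hydroxybenzoate 3 (not isolated)
Conditions: KHCO3 (1.1 equiv), MeI (1.05 equiv), DMF, 20 °C; then K2CO3 (2 equiv), allyl bromide (1.3 equiv), 60 °C
Reagents that add atoms: iodomethane, CI
Why: SN2 methylation of the carboxylate (hydrogencarbonate leaves the hydrogen-bonded phenol protonated) is followed in the same pot by Williamson O-allylation of the salicylate phenoxide once carbonate is added.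

Step 2
Reactants: 4 methyl 2-(allyloxy)-6-bromobenzoate
Product: 6 methyl 3-allyl-6-bromo-2-hydroxybenzoate, via ortho-allyl cyclohexadienone 5 (not isolated)
Conditions: N,N-diethylaniline, 195 °C, argon
Reagents that add atoms: none
Why: The aromatic Claisen rearrangement ([3,3]-sigmatropic shift) carries the allyl group to C3, the only unsubstituted ortho position, and the dienone tautomerises to the hydrogen-bonded salicylate.

Step 3
Reactants: 6 methyl 3-allyl-6-bromo-2-hydroxybenzoate
Product: 7 methyl 3-allyl-6-bromo-2-(methoxymethoxy)benzoate
Conditions: NaH (1.2 equiv), MOMCl (1.3 equiv), DMF, 0 → 20 °C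
Reagents that add atoms: chloromethyl methyl ether, COCCl
Why: MOM protection by Williamson-type alkylation, in which NaH fully deprotonates the hindered, hydrogen-bonded salicylate OH so that the reactive chloromethyl ether is captured on oxygen.

Step 4
Reactants: 7 methyl 3-allyl-6-bromo-2-(methoxymethoxy)benzoate; 8 2-methylbut-2-ene
Product: 9 methyl 6-bromo-2-(methoxymethoxy)-3-(3-methylbut-2-enyl)benzoate
Conditions: second-generation Grubbs catalyst RuCl2(=CHPh)(H2IMes)(PCy3) (3 mol %), 2-methylbut-2-ene (excess)/CH2Cl2, 40 °C, sealed vessel
Reagents that add atoms: none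
Why: Olefin cross-metathesis of the terminal allyl alkene with excess 2-methylbut-2-ene releases propene and installs the trisubstituted prenyl alkene, which does not react further, while aryl bromide, ester and acetal are tolerated.

Step 5
Reactants: 9 methyl 6-bromo-2-(methoxymethoxy)-3-(3-methylbut-2-enyl)benzoate
Product: 10 methyl 6-iodo-2-(methoxymethoxy)-3-(3-methylbut-2-enyl)benzoate
Conditions: CuI (10 mol %), trans-N,N'-dimethylcyclohexane-1,2-diamine (20 mol %), NaI (2 equiv), 1,4-dioxane, 110 °C
Reagents that add atoms: sodium iodide, [Na+].[I-]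
Why: The copper-catalysed aromatic Finkelstein halogen exchange is driven by precipitation of NaBr from dioxane and provides the more reactive C6 iodide needed for a low-temperature ring closure, with alkene, MOM ether and ester inert.

Step 6
Reactants: 10 methyl 6-iodo-2-(methoxymethoxy)-3-(3-methylbut-2-enyl)benzoate
Product: 11 6-iodo-2-(methoxymethoxy)-3-(3-methylbut-2-enyl)benzoic acid
Conditions: KOH (10 equiv), MeOH/H2O, 75 °C; then cold dilute HCl to pH 3
Reagents that add atoms: potassium hydroxide, [K+].[OH-]
Why: Saponification by hydroxide acyl substitution, heated with excess base because the ester is flanked by two ortho substituents, under conditions that MOM ether, aryl iodide and prenyl group tolerate.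

Step 7
Reactants: 12 creosol (2-methoxy-4-methylphenol)
Product: 14 2-hydroxy-3-methoxy-5-methylbenzaldehyde, via 2-(hydroxymethyl)-6-methoxy-4-methylphenol 13 (not isolated)
Conditions: MgCl2 (1.5 equiv), Et3N (3.75 equiv), (CH2O)n (6 equiv), MeCN, reflux; aqueous HCl work-up
Reagents that add atoms: formaldehyde (as paraformaldehyde), C=O
Why: Magnesium-phenoxide-directed ortho-formylation (Casnati–Skattebøl reaction), in which the chelated phenoxide is hydroxymethylated at the only free ortho position and the benzylic alkoxide is oxidised by hydride transfer to a second formaldehyde.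

Step 8
Reactants: 14 2-hydroxy-3-methoxy-5-methylbenzaldehyde
Product: 15 2,3-dihydroxy-5-methylbenzaldehyde
Conditions: BBr3 (2.5 equiv), CH2Cl2, −78 → 0 °C; then H2O
Reagents that add atoms: none
Why: Lewis-acid O-demethylation of the aryl methyl ether by BBr3 (bromide attacks the methyl group of the boron-complexed ether), the standard route from ortho-vanillin-type aldehydes to catechol aldehydes.

Step 9
Reactants: 15 2,3-dihydroxy-5-methylbenzaldehyde
Product: 16 2-hydroxy-3-(methoxymethoxy)-5-methylbenzaldehyde
Conditions: NaH (2.1 equiv), THF/DMF, 0 °C; then MOMCl (1.0 equiv), −20 → 0 °C; aqueous NH4Cl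
Reagents that add atoms: chloromethyl methyl ether, COCCl
Why: Regioselective Williamson etherification of the catechol dianion, in which the oxide on C3 is neither conjugated with nor chelated by the formyl group and is therefore the more nucleophilic site for one equivalent of the chloromethyl ether.

Step 10
Reactants: 16 2-hydroxy-3-(methoxymethoxy)-5-methylbenzaldehyde
Product: 17 2-(hydroxymethyl)-6-(methoxymethoxy)-4-methylphenol
Conditions: NaBH4 (1 equiv), MeOH, 0 °C
Reagents that add atoms: none
Why: Borohydride reduction of the aldehyde gives the benzylic alcohol and leaves the MOM ether and the phenol untouched.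

Step 11
Reactants: 11 6-iodo-2-(methoxymethoxy)-3-(3-methylbut-2-enyl)benzoic acid; 17 2-(hydroxymethyl)-6-(methoxymethoxy)-4-methylphenol
Product: 18 2-hydroxy-3-(methoxymethoxy)-5-methylbenzyl 6-iodo-2-(methoxymethoxy)-3-(3-methylbut-2-enyl)benzoate
Conditions: PPh3 (1.3 equiv), DIAD (1.3 equiv), THF, 0 → 20 °C; neutral work-up
Reagents that add atoms: none
Why: Mitsunobu esterification, in which the carboxylic acid (far more acidic than the phenol) is the pronucleophile and attacks the oxyphosphonium-activated benzylic CH2 by SN2, so that the hindered carbonyl needs no acyl substitution and the medium stays non-basic.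

Step 12
Reactants: 18 2-hydroxy-3-(methoxymethoxy)-5-methylbenzyl 6-iodo-2-(methoxymethoxy)-3-(3-methylbut-2-enyl)benzoate
Product: 20 4,11-bis(methoxymethoxy)-9-methyl-3-(3-methylbut-2-enyl)-7H-dibenzo[b,g][1,5]dioxocin-5-one, via monovalent copper phenoxide 19 (not isolated)
Conditions: mesitylcopper (2,4,6-Me3C6H2)Cu (1.05 equiv), pyridine/toluene, 0.003 M, 20 °C then 50 °C, argon
Reagents that add atoms: none
Why: Protonolysis of mesitylcopper by the ring B phenol gives the monovalent copper phenoxide 19 without any alkali base; the ester carbonyl on C1 of ring A chelates the copper and assists oxidative addition into the neighbouring C6–I bond, and the trivalent aryl(aryloxy)copper so formed reductively eliminates to make the C6–O bond and release CuI. The closest known reaction type is the intramolecular Ullmann diaryl ether cyclisation run through a preformed copper phenoxide in pyridine, as used for diaryl ether macrocycles. The eight-membered lactone closes by attack of the tethered oxygen on the ipso carbon C6 with the iodide leaving outside the new ring (8-exo at an aryl carbon), helped by a tether that consists of two arene edges and an ester and so has few freely rotating bonds. No stereocentre is formed. Ring closure has to outrun two competitors: 1,4-elimination of the ring A benzoate from the ortho-(acyloxymethyl)phenoxide to an ortho-quinone methide, held back because the phenoxide exists only bound to copper in a weakly polar, carbonate-free medium and because the iodide next to the chelating ester should allow coupling at or below 50 °C, and intermolecular coupling, which the short rigid tether and high dilution disfavour. Only one phenol is free, since O2 of ring A and O2' of ring B carry MOM groups.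

Step 13
Reactants: 20 4,11-bis(methoxymethoxy)-9-methyl-3-(3-methylbut-2-enyl)-7H-dibenzo[b,g][1,5]dioxocin-5-one
Product: 21 6-[2-(hydroxymethyl)-6-(methoxymethoxy)-4-methylphenoxy]-2-(methoxymethoxy)-3-(3-methylbut-2-enyl)benzoic acid
Conditions: LiOH·H2O (5 equiv), THF/H2O, 45 °C; then dilute HCl to pH 4 at 0 °C
Reagents that add atoms: lithium hydroxide, [Li+].[OH-]
Why: Lactone saponification (hydroxide addition to the ester carbonyl) opens the eight-membered ring and frees the carboxylate and the benzylic alcohol in one operation, while MOM ethers, diaryl ether and prenyl group are stable to base.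

Step 14
Reactants: 21 6-[2-(hydroxymethyl)-6-(methoxymethoxy)-4-methylphenoxy]-2-(methoxymethoxy)-3-(3-methylbut-2-enyl)benzoic acid
Product: 22 2-hydroxy-6-[2-hydroxy-6-(hydroxymethyl)-4-methylphenoxy]-3-(3-methylbut-2-enyl)benzoic acid (CNP0140656.0)
Conditions: 2 M aqueous HCl, MeOH/THF, 20 → 40 °C
Reagents that add atoms: none
Why: Acid-catalysed acetal exchange with methanol removes both MOM groups, and dilute acid near room temperature is chosen so that the prenyl alkene is not protonated and the doubly ortho-substituted acid is not esterified.

**Compound list**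

1 | 2-bromo-6-hydroxybenzoic acid | O=C(O)c1c(O)cccc1Br | starting material
2 | allyl bromide | C=CCBr | starting material
3 | methyl 2-bromo-6-hydroxybenzoate | COC(=O)c1c(O)cccc1Br | intermediate
4 | methyl 2-(allyloxy)-6-bromobenzoate | COC(=O)c1c(OCC=C)cccc1Br | intermediate
5 | methyl 5-allyl-2-bromo-6-oxocyclohexa-1,3-diene-1-carboxylate (racemic, transient) | COC(=O)C1=C(Br)C=CC(CC=C)C1=O | intermediate
6 | methyl 3-allyl-6-bromo-2-hydroxybenzoate | COC(=O)c1c(O)c(CC=C)ccc1Br | intermediate
7 | methyl 3-allyl-6-bromo-2-(methoxymethoxy)benzoate | COCOc1c(CC=C)ccc(Br)c1C(=O)OC | intermediate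
8 | 2-methylbut-2-ene | CC=C(C)C | starting material
9 | methyl 6-bromo-2-(methoxymethoxy)-3-(3-methylbut-2-enyl)benzoate | COCOc1c(CC=C(C)C)ccc(Br)c1C(=O)OC | intermediate
10 | methyl 6-iodo-2-(methoxymethoxy)-3-(3-methylbut-2-enyl)benzoate | COCOc1c(CC=C(C)C)ccc(I)c1C(=O)OC | intermediate
11 | 6-iodo-2-(methoxymethoxy)-3-(3-methylbut-2-enyl)benzoic acid | COCOc1c(CC=C(C)C)ccc(I)c1C(=O)O | intermediate
12 | creosol (2-methoxy-4-methylphenol) | COc1cc(C)ccc1O | starting material
13 | 2-(hydroxymethyl)-6-methoxy-4-methylphenol | COc1cc(C)cc(CO)c1O | intermediate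
14 | 2-hydroxy-3-methoxy-5-methylbenzaldehyde | COc1cc(C)cc(C=O)c1O | intermediate
15 | 2,3-dihydroxy-5-methylbenzaldehyde | Oc1cc(C)cc(C=O)c1O | intermediate
16 | 2-hydroxy-3-(methoxymethoxy)-5-methylbenzaldehyde | COCOc1cc(C)cc(C=O)c1O | intermediate
17 | 2-(hydroxymethyl)-6-(methoxymethoxy)-4-methylphenol | COCOc1cc(C)cc(CO)c1O | intermediate
18 | 2-hydroxy-3-(methoxymethoxy)-5-methylbenzyl 6-iodo-2-(methoxymethoxy)-3-(3-methylbut-2-enyl)benzoate | CC(C)=CCc1ccc(I)c(C(=O)OCc2cc(C)cc(OCOC)c2O)c1OCOC | intermediate
19 | monovalent copper phenoxide of 18 | CC(C)=CCc1ccc(I)c(C(=O)OCc2cc(C)cc(OCOC)c2O[Cu])c1OCOC | intermediate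
20 | 4,11-bis(methoxymethoxy)-9-methyl-3-(3-methylbut-2-enyl)-7H-dibenzo[b,g][1,5]dioxocin-5-one | CC(C)=CCc1ccc2Oc3c(OCOC)cc(C)cc3COC(=O)c2c1OCOC | intermediate
21 | 6-[2-(hydroxymethyl)-6-(methoxymethoxy)-4-methylphenoxy]-2-(methoxymethoxy)-3-(3-methylbut-2-enyl)benzoic acid | CC(C)=CCc1ccc(Oc2c(OCOC)cc(C)cc2CO)c(C(=O)O)c1OCOC | intermediate
22 | 2-hydroxy-6-[2-hydroxy-6-(hydroxymethyl)-4-methylphenoxy]-3-(3-methylbut-2-enyl)benzoic acid | CC(C)=CCc1ccc(Oc2c(O)cc(C)cc2CO)c(C(=O)O)c1O | target

**Step count**

Total steps: 14. Longest linear sequence: 10 steps (steps 1 to 6, then 11 to 14).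

**Steps most likely to fail**

Step 12 (ring closure). The copper phenoxide may lose the ring A benzoate by 1,4-elimination, and the resulting ortho-quinone methide would oligomerise; alternatively, oxidative addition may be too slow at 50 °C, so that heating is needed and the same fragmentation sets in. The fallback gives up the tether and sets out from iodo ester 10 and aldehyde 16. An intermolecular Ullmann etherification (CuI, N,N-dimethylglycine hydrochloride, Cs2CO3, 1,4-dioxane, 90 °C) should give methyl 6-[2-formyl-6-(methoxymethoxy)-4-methylphenoxy]-2-(methoxymethoxy)-3-(3-methylbut-2-enyl)benzoate F1, in which the carbon next to the phenoxide is a formyl group that cannot eliminate. NaBH4 in MeOH would reduce it to methyl 6-[2-(hydroxymethyl)-6-(methoxymethoxy)-4-methylphenoxy]-2-(methoxymethoxy)-3-(3-methylbut-2-enyl)benzoate F2, and KOH in aqueous MeOH at 75 °C would hydrolyse the ester. The route is rejoined at seco acid 21.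

Step 11 (Mitsunobu esterification beside a free phenol). Activation of the benzylic alcohol next to the unprotected phenol may lead to self-condensation through a quinone-methide-type pathway, or to O-alkylation of the phenol in place of the acid. The fallback masks the phenol and sets out from aldehyde 16. Silylation (TBSCl, imidazole, DMF) would give 2-[tert-butyl(dimethyl)silyloxy]-3-(methoxymethoxy)-5-methylbenzaldehyde F3, and NaBH4 in MeOH at 0 °C would give [2-[tert-butyl(dimethyl)silyloxy]-3-(methoxymethoxy)-5-methylphenyl]methanol F4. Mitsunobu esterification with acid 11 would give 2-[tert-butyl(dimethyl)silyloxy]-3-(methoxymethoxy)-5-methylbenzyl 6-iodo-2-(methoxymethoxy)-3-(3-methylbut-2-enyl)benzoate F5. Desilylation with HF·pyridine in THF, an acidic medium in which the phenol is never present as phenoxide, rejoins the route at ester 18.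

Step 9 (selective MOM protection). Site selectivity between the two catechol oxygens may be poor, or double alkylation may occur. The fallback differentiates the oxygens by a cyclic acetal and sets out from catechol aldehyde 15. NaBH4 in MeOH would give 3-(hydroxymethyl)-5-methylbenzene-1,2-diol F6. 2,2-Dimethoxypropane with catalytic pyridinium tosylate in acetone at 20 °C should tie the benzylic hydroxyl and the adjacent phenol into 2,2,6-trimethyl-4H-1,3-benzodioxin-8-ol F7. MOMCl with i-Pr2NEt in CH2Cl2 would protect the remaining phenol as 8-(methoxymethoxy)-2,2,6-trimethyl-4H-1,3-benzodioxine F8. Aqueous acetic acid at 20 °C should hydrolyse the ketal much faster than the formaldehyde acetal, and the route is rejoined at alcohol 17.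

**Further compounds**

F1 | step 12 | methyl 6-[2-formyl-6-(methoxymethoxy)-4-methylphenoxy]-2-(methoxymethoxy)-3-(3-methylbut-2-enyl)benzoate | CC(C)=CCc1ccc(Oc2c(OCOC)cc(C)cc2C=O)c(C(=O)OC)c1OCOC
F2 | step 12 | methyl 6-[2-(hydroxymethyl)-6-(methoxymethoxy)-4-methylphenoxy]-2-(methoxymethoxy)-3-(3-methylbut-2-enyl)benzoate | CC(C)=CCc1ccc(Oc2c(OCOC)cc(C)cc2CO)c(C(=O)OC)c1OCOC
F3 | step 11 | 2-[tert-butyl(dimethyl)silyloxy]-3-(methoxymethoxy)-5-methylbenzaldehyde | COCOc1cc(C)cc(C=O)c1O[Si](C)(C)C(C)(C)C
F4 | step 11 | [2-[tert-butyl(dimethyl)silyloxy]-3-(methoxymethoxy)-5-methylphenyl]methanol | COCOc1cc(C)cc(CO)c1O[Si](C)(C)C(C)(C)C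
F5 | step 11 | 2-[tert-butyl(dimethyl)silyloxy]-3-(methoxymethoxy)-5-methylbenzyl 6-iodo-2-(methoxymethoxy)-3-(3-methylbut-2-enyl)benzoate | CC(C)=CCc1ccc(I)c(C(=O)OCc2cc(C)cc(OCOC)c2O[Si](C)(C)C(C)(C)C)c1OCOC
F6 | step 9 | 3-(hydroxymethyl)-5-methylbenzene-1,2-diol | Cc1cc(O)c(O)c(CO)c1
F7 | step 9 | 2,2,6-trimethyl-4H-1,3-benzodioxin-8-ol | Cc1cc(O)c2OC(C)(C)OCc2c1
F8 | step 9 | 8-(methoxymethoxy)-2,2,6-trimethyl-4H-1,3-benzodioxine | COCOc1cc(C)cc2COC(C)(C)Oc12
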